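| flask | starting material | partner | second substrate | remark | time |
|---|---|---|---|---|---|
| gamma | 0.050 M | 0.85 equiv | 1 equiv | run made earlier |  |
| alpha | 0.050 M | 1.5 equiv | 1 equiv | run made earlier |  |
| eta | 0.050 M | 2 equiv | 1 equiv | run made earlier |  |
| south | 0.050 M | 1.10 equiv | 1.00 equiv |  | 8.0 min |
| east | 0.050 M | 2.20 equiv | 1.00 equiv |  | 5.0 min |

- gamma (time / min: target / %, starting material / %): 1.00: 6.1, 92.4; 2.00: 13.1, 83.8; 3.00: 17.4, 78.3; 4.00: 21.5, 71.5
- alpha (time / min: target / %, starting material / %): 0.333: 5.9, 94.0; 0.667: 9.0, 89.4; 1.50: 17.8, 78.3; 4.00: 37.1, 55.2
- eta (time / min: target / %, starting material / %): 1.00: 17.1, 79.8; 2.00: 28.8, 64.5; 3.00: 37.8, 55.4; 4.00: 45.3, 45.6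

(standard deviation of a reading: 1 percentage point)

1. the flask that ends with the higher amount of target, in percent of the starting material charged, or "neither" when 2 percentage points or less lies between them (south / east / neither)
2. final target, as a percentage of the starting material charged, in south
3. final target, as a percentage of the starting material charged, in east

- what was read earlier has a scatter of 1 percentage point, one standard deviation

- Distrust the time of reading: gamma, alpha and eta end at 4.00 min, but south is read at 8.0 min and east at 5.0 min, so your next charge hangs on what extra minutes cost.
- Call loss whatever is neither starting material nor target, and suppose it grows as G[starting material][target], both as fractions of the charge.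
- Replace each curve by its mean, halfway between its ends, and the pooled last readings give 0.148 min⁻¹ for G, the loss constant.
- Check that shortcut on eta: the means give 1.04 times the reading-by-reading sum, a small error.
- So loss over target is the loss number N, which is G times mean [starting material] times half the time, and target is the starting material consumed divided by 1 + N.
- My own reckoning takes a second-order law from eta, 0.117 min⁻¹ per equivalent. South keeps 48.1% starting material, so N is 0.439 and target 36.1%. East keeps 34.9%, so N is 0.250 and target 52.1%.
- The forecast says east, with south at 43% and east at 55%, taking target as “a steady fraction of starting material consumed”. My south is lower than the forecast's, but we agree on the decision: charge east.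
- The flasks give 35.9% in south and 52.1% in east, so east ends higher.

    starting material + partner → target (k = 2.20 L mol⁻¹ min⁻¹)
    second substrate + partner → second product (k = 0.804 L mol⁻¹ min⁻¹)
    starting material + second substrate → cross product (k = 0.0558 L mol⁻¹ min⁻¹)
    target → over-reaction product (k = 2.51 × 10⁻⁴ min⁻¹)
    starting material + target → side product (k = 1.36 L mol⁻¹ min⁻¹)

- Loss over target, read from the results, is 0.494 in south and 0.246 in east, beside the reckoned 0.439 and 0.250. Of the two settings that differ, the equivalents of partner are the largest single effect between the flasks: with that difference taken away, east falls from 52.1% to 30.4% target, whereas with the difference in time taken away, east rises to 60.0%.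
- Now take south read at 30 min, with 13.7% starting material left: G gives N = 1.27 and target 38.0%. The computed flask holds 38.1% target.

The runs are simulated from invented constants; noise was put on by code.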